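**Plan**

- Retrosynthesis: the acyl C16–O bond of the seven-membered lactone is cut first, then C11–C12. C11 (secondary, oxygen-bearing) and C12 (tertiary, oxygen- and methyl-bearing) are neighbours in the 14-membered ring, which is the pattern left by joining an aldehyde reductively to a methyl ketone. Next come the oxolane C4–O and the C8–O bonds (epoxide cascade), then C9–C10, C7–C8, C5–C6 and C3–C4.
- Forward: the C12–C3 keto aldehyde from (R)-limonene oxide is extended linearly to C11 (C3–C4 Nozaki–Hiyama–Kishi, C5–C6 Johnson–Claisen, C7–C8 Grignard, C9–C10 Johnson–Claisen). The oxolane then forms together with a temporary C8–C11 γ-lactone, the 14-membered carbocycle closes by titanium pinacol coupling, and the seven-membered lactone is closed last.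
- Stereochemistry: C1 comes from (R)-limonene and both E-alkenes from the Claisen chair. C3, C4, C7 and C8 come from a double Shi epoxidation (L-fructose-derived ketone) followed by a stereospecific anti, 5-exo cascade. C11 and C12 are set in the pinacol coupling.

Key step: step 15

Numbering: target numbering is used throughout (C1–C14 ring carbons, C15 the alkene carbon on C1, C16 the lactone carbonyl, C17 the =CH2, C18/C19/C20 the methyls on C4/C8/C12).
Assumption: the L-fructose-derived enantiomer of the Shi ketone is taken as purchasable (otherwise made from L-sorbose), and commercial (+)-limonene 1,2-oxide is taken to carry the (4R) centre of (R)-limonene.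

**Route**

Step 1
Reactants: 1 (+)-limonene 1,2-oxide [(4R), cis/trans mixture]
Product: 3 (3R)-6-oxo-3-(prop-1-en-2-yl)heptanal, via limonene-1,2-diol 2 (not isolated)
Conditions: H5IO6 (1.1 equiv), THF–H2O, 0 °C → rt
Reagents that add atoms: water, O
Why: Periodic acid opens the epoxide to diol 2 and cleaves the glycol in the same flask (Malaprade-type cleavage), leaving the isopropenyl group and the future C1 centre of (R)-limonene untouched.

Step 2
Reactants: 3 (3R)-6-oxo-3-(prop-1-en-2-yl)heptanal; 4 2-bromopropene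
Product: 5 (5R,7RS)-7-hydroxy-8-methyl-5-(prop-1-en-2-yl)non-8-en-2-one
Conditions: CrCl2 (4 equiv), NiCl2 (1 mol%), DMF, rt
Reagents that add atoms: none
Why: Nozaki–Hiyama–Kishi addition: the 2-propenylchromium species adds to aldehydes but not to methyl ketones, so C3–C4 forms without protecting C12, and the C3 carbinol epimers are erased in step 4.

Step 3
Reactants: 5 (5R,7RS)-7-hydroxy-8-methyl-5-(prop-1-en-2-yl)non-8-en-2-one
Product: 6 (3RS,5R)-2-methyl-7-(2-methyl-1,3-dioxolan-2-yl)-5-(prop-1-en-2-yl)hept-1-en-3-ol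
Conditions: HOCH2CH2OH, PPTS (pyridinium p-toluenesulfonate, cat.), benzene, reflux, Dean–Stark
Reagents that add atoms: ethylene glycol, OCCO
Why: Acid-catalysed ketalisation with azeotropic removal of water masks C12 for the hydride and organometallic steps, and PPTS is too weak to ionise or transpose the allylic alcohol.

Step 4
Reactants: 6 (3RS,5R)-2-methyl-7-(2-methyl-1,3-dioxolan-2-yl)-5-(prop-1-en-2-yl)hept-1-en-3-ol; 7 triethyl orthoacetate
Product: 9 ethyl (4E,7R)-4-methyl-9-(2-methyl-1,3-dioxolan-2-yl)-7-(prop-1-en-2-yl)non-4-enoate, via ketene acetal 8 (not isolated)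
Conditions: EtCO2H (cat.), neat 7, 140 °C, EtOH distilled off
Reagents that add atoms: none
Why: Johnson–Claisen rearrangement: ketene acetal 8 undergoes a chair [3,3] shift with the C2 chain equatorial, forming C5–C6 and the E-trisubstituted C3=C4 alkene while destroying the C3 carbinol centre.

Step 5
Reactants: 9 ethyl (4E,7R)-4-methyl-9-(2-methyl-1,3-dioxolan-2-yl)-7-(prop-1-en-2-yl)non-4-enoate
Product: 10 (4E,7R)-4-methyl-9-(2-methyl-1,3-dioxolan-2-yl)-7-(prop-1-en-2-yl)non-4-enal
Conditions: iBu2AlH (1.1 equiv), CH2Cl2, −78 °C; MeOH, aq. KNaC4H4O6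
Reagents that add atoms: none
Why: Partial ester reduction: the tetrahedral aluminium hemiacetal is stable at −78 °C and releases the C7 aldehyde only on work-up.

Step 6
Reactants: 10 (4E,7R)-4-methyl-9-(2-methyl-1,3-dioxolan-2-yl)-7-(prop-1-en-2-yl)non-4-enal; 11 2-propenylmagnesium bromide
Product: 12 (3RS,6E,9R)-2,6-dimethyl-11-(2-methyl-1,3-dioxolan-2-yl)-9-(prop-1-en-2-yl)undeca-1,6-dien-3-ol
Conditions: THF, −78 → 0 °C; aq. NH4Cl
Reagents that add atoms: none
Why: Grignard addition to the aldehyde forms C7–C8 while the ketone is masked as the dioxolane, and the C7 epimers converge in step 7.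

Step 7
Reactants: 12 (3RS,6E,9R)-2,6-dimethyl-11-(2-methyl-1,3-dioxolan-2-yl)-9-(prop-1-en-2-yl)undeca-1,6-dien-3-ol; 7 triethyl orthoacetate
Product: 14 ethyl (4E,8E,11R)-4,8-dimethyl-13-(2-methyl-1,3-dioxolan-2-yl)-11-(prop-1-en-2-yl)trideca-4,8-dienoate, via ketene acetal 13 (not isolated)
Conditions: EtCO2H (cat.), neat 7, 140 °C, EtOH distilled off
Reagents that add atoms: none
Why: Second Johnson–Claisen rearrangement: the same chair control gives the E-C7=C8 alkene, forms C9–C10 and delivers C11 at the carboxyl oxidation level.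

Step 8
Reactants: 14 ethyl (4E,8E,11R)-4,8-dimethyl-13-(2-methyl-1,3-dioxolan-2-yl)-11-(prop-1-en-2-yl)trideca-4,8-dienoate
Product: 15 (4E,8E,11R)-4,8-dimethyl-13-(2-methyl-1,3-dioxolan-2-yl)-11-(prop-1-en-2-yl)trideca-4,8-dienoic acid
Conditions: LiOH, THF–MeOH–H2O, rt; then 1 M HCl at 0 °C to pH 4
Reagents that add atoms: lithium hydroxide, [Li+].[OH-]
Why: Saponification frees the carboxylic acid that serves as the internal nucleophile of the cascade, and the brief cold acidification to pH 4 leaves the dioxolane intact.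

Step 9
Reactants: 15 (4E,8E,11R)-4,8-dimethyl-13-(2-methyl-1,3-dioxolan-2-yl)-11-(prop-1-en-2-yl)trideca-4,8-dienoic acid
Product: 18 hydroxy oxolane lactone (3S,4R,7S,8R), via bis-epoxy acid 16 (not isolated), via epoxy hydroxy lactone 17 (not isolated)
Conditions: ent-Shi ketone (1,2:4,5-di-O-isopropylidene-β-L-erythro-2,3-hexodiulo-2,6-pyranose, 0.6 equiv), KHSO5 (as 2KHSO5·KHSO4·K2SO4, 2.6 equiv), K2CO3, Bu4NHSO4, MeCN–CH2(OMe)2–aq. Na2B4O7 buffer, 0 °C; NaH2PO4 to pH 4, extraction; CSA (camphor-10-sulfonic acid, 0.1 equiv), CH2Cl2, 0 °C → rt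
Reagents that add atoms: potassium peroxymonosulfate, [K+].[O-]S(=O)(=O)OO
Why: Shi epoxidation through the spiro transition state of the L-fructose-derived dioxirane should give the (3S,4S) and (7S,8S) epoxides of the two E-trisubstituted alkenes (the hindered 1,1-disubstituted isopropenyl alkene reacts more slowly, so the oxidant is limited); under acid the carboxyl group then opens the 7,8-epoxide at C8 and the freed C7 hydroxyl opens the 3,4-epoxide at C4, two Baldwin-favoured 5-exo-tet anti openings at the tertiary carbons that invert C8 and C4 and retain C7 and C3.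

Step 10
Reactants: 18 hydroxy oxolane lactone (3S,4R,7S,8R)
Product: 19 3-O-TBS ether of 18
Conditions: TBSOTf, 2,6-lutidine, CH2Cl2, −78 → 0 °C
Reagents that add atoms: tert-butyldimethylsilyl triflate, CC(C)(C)[Si](C)(C)OS(=O)(=O)C(F)(F)F
Why: Silyl triflate silylation caps the only free hydroxyl (the hindered secondary C3–OH), and the ketone-derived dioxolane and the lactone tolerate silyl triflate with a hindered pyridine base.

Step 11
Reactants: 19 3-O-TBS ether of 18
Product: 20 Weinreb amide with free tertiary 8-OH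
Conditions: MeNH(OMe)·HCl, iPrMgCl, THF, −20 → 0 °C; aq. NH4Cl; crude product used at once
Reagents that add atoms: N,O-dimethylhydroxylamine hydrochloride, CNOC.Cl
Why: Weinreb amide formation by aminolysis of the γ-lactone with the magnesium amide; the basic medium keeps the freed tertiary C8 alkoxide from closing back, and C8 keeps its configuration because only the acyl C–O bond breaks.

Step 12
Reactants: 20 Weinreb amide with free tertiary 8-OH
Product: 21 8-O-TES ether of 20
Conditions: TESOTf, 2,6-lutidine, CH2Cl2, −78 °C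
Reagents that add atoms: triethylsilyl triflate, CC[Si](CC)(CC)OS(=O)(=O)C(F)(F)F
Why: Silyl triflate silylation is fast enough for a tertiary alcohol at −78 °C to outrun relactonisation, and the C8 oxygen must be capped so that the C11 aldehyde cannot close to a lactol.

Step 13
Reactants: 21 8-O-TES ether of 20
Product: 22 C11 aldehyde with C12 dioxolane
Conditions: iBu2AlH (1.5 equiv), THF, −78 °C; aq. KNaC4H4O6
Reagents that add atoms: none
Why: Weinreb amide reduction: the chelated tetrahedral aluminium intermediate survives until work-up, so the aldehyde is not over-reduced.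

Step 14
Reactants: 22 C11 aldehyde with C12 dioxolane
Product: 23 keto aldehyde (1R,3S,4R,7S,8R)
Conditions: PPTS (0.3 equiv), acetone–H2O (10:1), 45 °C
Reagents that add atoms: water, O
Why: Acid-catalysed ketal hydrolysis: the dioxolane of a dialkyl ketone is cleaved by PPTS under conditions that a secondary TBS ether and a tertiary TES ether survive, and the aldehyde has no stereocentre at its α-carbon.

Step 15
Reactants: 23 keto aldehyde (1R,3S,4R,7S,8R)
Product: 24 macrocyclic 11,12-diol (1R,3S,4R,7S,8R,11R,12R)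
Conditions: TiCl3(DME)1.5 (12 equiv), Zn–Cu couple (30 equiv), DME, reflux (reagent formation); then 23 added by syringe pump over 30 h at 25 °C (about 2 mM final); aq. K2CO3
Reagents that add atoms: none
Why: Low-valent titanium, made by reducing TiCl3(DME)1.5 with the Zn–Cu couple, gives one electron to the C11 aldehyde and one to the C12 ketone, the two titanium-bound ketyls combine to form the C11–C12 bond, and the titanium diolate is hydrolysed by aqueous K2CO3 to diol 24. The closest known reaction type is the McMurry titanium pinacol macrocyclisation of keto aldehydes, which has been used to close 14-membered cembranoid diols. The 14-membered carbocycle closes end to end by ketyl–ketyl combination, kept intramolecular by syringe-pump addition to high dilution, with the oxolane and the C1 branch shortening the flexible part of the chain. C11 and C12 are created together: the trans (11R*,12R*) relationship is the one that large-ring titanium pinacol couplings should favour, whereas the choice between (11R,12R) and (11S,12S) rests only on the conformation fixed by the oxolane, the C1 centre and the two silyl ethers and cannot be predicted with confidence. The step needs ketyl coupling to win over deoxygenation to the alkene and over ketyl addition to the isopropenyl group; running it at 25 °C stops at the diolate, and the isopropenyl alkene is unactivated and carries no ester. Silyl ethers and the oxolane are inert to the reagent.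

Step 16
Reactants: 24 macrocyclic 11,12-diol (1R,3S,4R,7S,8R,11R,12R)
Product: 25 macrocyclic 3,8,11,12-tetraol
Conditions: HF·pyridine, THF, 0 → 40 °C
Reagents that add atoms: none
Why: Fluoride-driven cleavage of both Si–O bonds (strong Si–F bond) frees C3–OH and C8–OH at a stage where the molecule has no group sensitive to HF·pyridine.

Step 17
Reactants: 25 macrocyclic 3,8,11,12-tetraol
Product: 26 3,11-diacetate with free tertiary 8-OH and 12-OH
Conditions: Ac2O (2.5 equiv), pyridine, DMAP (4-dimethylaminopyridine, cat.), CH2Cl2, 0 °C → rt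
Reagents that add atoms: acetic anhydride, CC(=O)OC(C)=O
Why: DMAP-catalysed acetylation is selective for the two secondary hydroxyls (C3, C11) over the two tertiary ones (C8, C12), so both acetates of the target are placed in one step.

Step 18
Reactants: 26 3,11-diacetate with free tertiary 8-OH and 12-OH
Product: 27 allylic alcohol (C16–OH)
Conditions: SeO2 (0.5 equiv), tBuOOH (4 equiv), CH2Cl2, rt
Reagents that add atoms: selenium dioxide, O=[Se]=O; tert-butyl hydroperoxide, CC(C)(C)OO
Why: Riley-type allylic oxidation: ene reaction at the terminal CH2 followed by [2,3]-shift oxidises the methyl group of the 1,1-disubstituted alkene (methyl is preferred over the C1 methine), and the molecule holds no other alkene.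

Step 19
Reactants: 27 allylic alcohol (C16–OH)
Product: 29 hydroxy acid (C16 carboxylic acid), via enal 28 (not isolated)
Conditions: MnO2, CH2Cl2, rt, filtration; then NaClO2, NaH2PO4, 2-methyl-2-butene, tBuOH–H2O, rt
Reagents that add atoms: sodium chlorite, [Na+].[O-]Cl=O
Why: MnO2 oxidises only the allylic primary alcohol to enal 28, and Pinnick oxidation with a hypochlorite scavenger converts the enal to the acid without touching the alkene, the acetates or the tertiary alcohols.

Step 20
Reactants: 29 hydroxy acid (C16 carboxylic acid)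
Product: 31 querciformolide C, via mixed anhydride 30 (not isolated)
Conditions: 2,4,6-Cl3C6H2COCl, Et3N, THF, rt; then slow addition to DMAP (5 equiv), toluene, 80 °C
Reagents that add atoms: none
Why: Yamaguchi lactonisation: the acyl-pyridinium from mixed anhydride 30 is attacked by the tertiary C12 hydroxyl, the only hydroxyl that can close a small (seven-membered) ring, since C8–OH would need a ring of ten or more atoms and both secondary hydroxyls are acetylated; C12 keeps its configuration because its C–O bond is not broken.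

**Compound list**

1 | (+)-limonene 1,2-oxide, (4R)-1-methyl-4-(prop-1-en-2-yl)-7-oxabicyclo[4.1.0]heptane, cis/trans mixture | C=C(C)[C@@H]1CCC2(C)OC2C1 | starting material
2 | limonene-1,2-diol, (4R)-1-methyl-4-(prop-1-en-2-yl)cyclohexane-1,2-diol | C=C(C)[C@@H]1CCC(C)(O)C(O)C1 | intermediate (not isolated)
3 | (3R)-6-oxo-3-(prop-1-en-2-yl)heptanal | CC(=O)CC[C@@H](C(C)=C)CC=O | intermediate
4 | 2-bromopropene | CC(Br)=C | starting material
5 | (5R,7RS)-7-hydroxy-8-methyl-5-(prop-1-en-2-yl)non-8-en-2-one | CC(=O)CC[C@@H](C(C)=C)CC(O)C(C)=C | intermediate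
6 | (3RS,5R)-2-methyl-7-(2-methyl-1,3-dioxolan-2-yl)-5-(prop-1-en-2-yl)hept-1-en-3-ol | CC1(OCCO1)CC[C@@H](C(C)=C)CC(O)C(C)=C | intermediate
7 | triethyl orthoacetate | CC(OCC)(OCC)OCC | starting material
8 | ketene acetal, 1-ethoxyvinyl ether of 6 | CC1(OCCO1)CC[C@@H](C(C)=C)CC(OC(=C)OCC)C(C)=C | intermediate (not isolated)
9 | ethyl (4E,7R)-4-methyl-9-(2-methyl-1,3-dioxolan-2-yl)-7-(prop-1-en-2-yl)non-4-enoate | CC1(OCCO1)CC[C@@H](C(C)=C)C/C=C(C)/CCC(=O)OCC | intermediate
10 | (4E,7R)-4-methyl-9-(2-methyl-1,3-dioxolan-2-yl)-7-(prop-1-en-2-yl)non-4-enal | CC1(OCCO1)CC[C@@H](C(C)=C)C/C=C(C)/CCC=O | intermediate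
11 | 2-propenylmagnesium bromide | CC(=C)[Mg]Br | starting material
12 | (3RS,6E,9R)-2,6-dimethyl-11-(2-methyl-1,3-dioxolan-2-yl)-9-(prop-1-en-2-yl)undeca-1,6-dien-3-ol | CC1(OCCO1)CC[C@@H](C(C)=C)C/C=C(C)/CCC(O)C(C)=C | intermediate
13 | ketene acetal, 1-ethoxyvinyl ether of 12 | CC1(OCCO1)CC[C@@H](C(C)=C)C/C=C(C)/CCC(OC(=C)OCC)C(C)=C | intermediate (not isolated)
14 | ethyl (4E,8E,11R)-4,8-dimethyl-13-(2-methyl-1,3-dioxolan-2-yl)-11-(prop-1-en-2-yl)trideca-4,8-dienoate | CC1(OCCO1)CC[C@@H](C(C)=C)C/C=C(C)/CC/C=C(C)/CCC(=O)OCC | intermediate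
15 | (4E,8E,11R)-4,8-dimethyl-13-(2-methyl-1,3-dioxolan-2-yl)-11-(prop-1-en-2-yl)trideca-4,8-dienoic acid | CC1(OCCO1)CC[C@@H](C(C)=C)C/C=C(C)/CC/C=C(C)/CCC(=O)O | intermediate
16 | bis-epoxy acid, (4S,5S,8S,9S,11R)-4,5:8,9-diepoxy-4,8-dimethyl-13-(2-methyl-1,3-dioxolan-2-yl)-11-(prop-1-en-2-yl)tridecanoic acid (3S,4S,7S,8S in target numbering) | CC1(OCCO1)CC[C@@H](C(C)=C)C[C@@H]2O[C@@]2(C)CC[C@@H]3O[C@@]3(C)CCC(=O)O | intermediate (not isolated)
17 | epoxy hydroxy lactone: C8–C11 γ-lactone (8R), free (7S)-hydroxyl, intact (3S,4S)-epoxide, C12 dioxolane | CC1(OCCO1)CC[C@@H](C(C)=C)C[C@@H]2O[C@@]2(C)CC[C@H](O)[C@@]3(C)CCC(=O)O3 | intermediate (not isolated)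
18 | hydroxy oxolane lactone, (5R)-5-[(2S,5R)-5-{(1S,3R)-1-hydroxy-5-(2-methyl-1,3-dioxolan-2-yl)-3-(prop-1-en-2-yl)pentyl}-5-methyloxolan-2-yl]-5-methyloxolan-2-one (3S,4R,7S,8R in target numbering) | CC1(OCCO1)CC[C@@H](C(C)=C)C[C@H](O)[C@@]2(C)CC[C@H](O2)[C@@]3(C)CCC(=O)O3 | intermediate
19 | 3-O-tert-butyldimethylsilyl ether of 18 | CC1(OCCO1)CC[C@@H](C(C)=C)C[C@H](O[Si](C)(C)C(C)(C)C)[C@@]2(C)CC[C@H](O2)[C@@]3(C)CCC(=O)O3 | intermediate
20 | Weinreb amide (N-methoxy-N-methyl amide at C11) with free tertiary (8R)-OH, 3-OTBS, 4,7-oxolane, C12 dioxolane | CC1(OCCO1)CC[C@@H](C(C)=C)C[C@H](O[Si](C)(C)C(C)(C)C)[C@@]2(C)CC[C@H](O2)[C@](C)(O)CCC(=O)N(C)OC | intermediate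
21 | 8-O-triethylsilyl ether of 20 | CC1(OCCO1)CC[C@@H](C(C)=C)C[C@H](O[Si](C)(C)C(C)(C)C)[C@@]2(C)CC[C@H](O2)[C@](C)(O[Si](CC)(CC)CC)CCC(=O)N(C)OC | intermediate
22 | C11 aldehyde with 3-OTBS, 8-OTES, 4,7-oxolane, C12 dioxolane (1R,3S,4R,7S,8R) | CC1(OCCO1)CC[C@@H](C(C)=C)C[C@H](O[Si](C)(C)C(C)(C)C)[C@@]2(C)CC[C@H](O2)[C@](C)(O[Si](CC)(CC)CC)CCC=O | intermediate
23 | keto aldehyde: C12 methyl ketone and C11 aldehyde, C1 isopropenyl, 3-OTBS, 4,7-oxolane, 8-OTES (1R,3S,4R,7S,8R) | CC(=O)CC[C@@H](C(C)=C)C[C@H](O[Si](C)(C)C(C)(C)C)[C@@]1(C)CC[C@H](O1)[C@](C)(O[Si](CC)(CC)CC)CCC=O | intermediate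
24 | macrocyclic 11,12-diol: 14-membered carbocycle, 3-OTBS, 8-OTES, 4,7-oxolane, C1 isopropenyl (1R,3S,4R,7S,8R,11R,12R) | C[C@@]1(O)CC[C@@H](C(C)=C)C[C@H](O[Si](C)(C)C(C)(C)C)[C@@]2(C)CC[C@H](O2)[C@](C)(O[Si](CC)(CC)CC)CC[C@H]1O | intermediate
25 | macrocyclic 3,8,11,12-tetraol (1R,3S,4R,7S,8R,11R,12R) | C[C@@]1(O)CC[C@@H](C(C)=C)C[C@H](O)[C@@]2(C)CC[C@H](O2)[C@](C)(O)CC[C@H]1O | intermediate
26 | 3,11-diacetate of 25 (free tertiary 8-OH and 12-OH) | C[C@@]1(O)CC[C@@H](C(C)=C)C[C@H](OC(C)=O)[C@@]2(C)CC[C@H](O2)[C@](C)(O)CC[C@H]1OC(C)=O | intermediate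
27 | allylic alcohol: 26 with CH2=C(CH2OH) on C1 | C[C@@]1(O)CC[C@@H](C(CO)=C)C[C@H](OC(C)=O)[C@@]2(C)CC[C@H](O2)[C@](C)(O)CC[C@H]1OC(C)=O | intermediate
28 | enal: 26 with CH2=C(CHO) on C1 | C[C@@]1(O)CC[C@@H](C(C=O)=C)C[C@H](OC(C)=O)[C@@]2(C)CC[C@H](O2)[C@](C)(O)CC[C@H]1OC(C)=O | intermediate (not isolated)
29 | hydroxy acid: 26 with CH2=C(CO2H) on C1 | C[C@@]1(O)CC[C@@H](C(C(=O)O)=C)C[C@H](OC(C)=O)[C@@]2(C)CC[C@H](O2)[C@](C)(O)CC[C@H]1OC(C)=O | intermediate
30 | mixed anhydride of 29 with 2,4,6-trichlorobenzoic acid | C[C@@]1(O)CC[C@@H](C(C(=O)OC(=O)c3c(Cl)cc(Cl)cc3Cl)=C)C[C@H](OC(C)=O)[C@@]2(C)CC[C@H](O2)[C@](C)(O)CC[C@H]1OC(C)=O | intermediate (not isolated)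
31 | querciformolide C (1R,3S,4R,7S,8R,11R,12R) | C=C1C(=O)O[C@]2(C)CC[C@@H]1C[C@H](OC(C)=O)[C@@]1(C)CC[C@H](O1)[C@](C)(O)CC[C@H]2OC(C)=O | target

**Count and risks**

Total step count: 20. Longest linear sequence: 20 steps (1 → 31).

Steps most likely to fail:

1. Step 15. The ring closure may lose to intermolecular coupling, and facial selectivity may be poor, so that the ketyls combine on the other face and the (11S,12S) trans-diol predominates. The fallback sets out from 23 and comes back at 31; it keeps the coupling but uses its other trans product and makes the lactone C–O bond by carboxylate attack on an epoxide, which inverts both new centres.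
   - The (11S,12S)-diol F1 is mesylated at the secondary C11 hydroxyl (MsCl, Et3N) to the mesylate F2.
   - K2CO3 in MeOH closes the (11R,12S)-epoxide F3 by attack of the C12 alkoxide on C11 with inversion; the C8 silyl ether is kept on so that this oxygen does not open the epoxide.
   - SeO2/tBuOOH gives the allylic alcohol F4, MnO2 the epoxy enal F5 and NaClO2 the epoxy acid F6.
   - Catalytic CSA lets the acid open the epoxide at the tertiary C12 (7-exo, inversion) to the silylated 11-hydroxy lactone F7, now (11R,12R).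
   - HF·pyridine gives the triol lactone F8, and Ac2O/pyridine/DMAP acetylates C3 and C11 to 31.

2. Step 20. Acylation of the hindered tertiary C12 hydroxyl may be too slow, so that the activated acid is consumed by dimerisation or by amine addition to the acrylate. The fallback sets out from 27 and comes back at 31; it forms the C12–O–C16 bond by hemiacetal formation and oxidation instead of acyl substitution. TEMPO (cat.) with PhI(OAc)2 in CH2Cl2 oxidises 27 to enal 28; the C12 hydroxyl adds reversibly to the aldehyde to give the seven-membered lactol F9, which the same oxidant takes to 31.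

3. Step 18. Ene attack at the C1 methine, over-oxidation and selenium-bound by-products may erode a late intermediate. The fallback sets out from 26 and comes back at 28, which is oxidised to 29 as in step 19. Ene-type chlorination with HOCl (Ca(OCl)2, CO2, CH2Cl2–H2O, 0 °C) gives the allylic chloride F10, and N-methylmorpholine N-oxide in MeCN converts it to enal 28 (Ganem oxidation).

Further compounds
F1 | step 15 | (11S,12S)-diastereomer of diol 24 (3-OTBS, 8-OTES) | C[C@]1(O)CC[C@@H](C(C)=C)C[C@H](O[Si](C)(C)C(C)(C)C)[C@@]2(C)CC[C@H](O2)[C@](C)(O[Si](CC)(CC)CC)CC[C@@H]1O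
F2 | step 15 | 11-O-methanesulfonate of F1 | C[C@]1(O)CC[C@@H](C(C)=C)C[C@H](O[Si](C)(C)C(C)(C)C)[C@@]2(C)CC[C@H](O2)[C@](C)(O[Si](CC)(CC)CC)CC[C@@H]1OS(C)(=O)=O
F3 | step 15 | (11R,12S)-11,12-epoxide (3-OTBS, 8-OTES, C1 isopropenyl) | C[C@]12CC[C@@H](C(C)=C)C[C@H](O[Si](C)(C)C(C)(C)C)[C@@]3(C)CC[C@H](O3)[C@](C)(O[Si](CC)(CC)CC)CC[C@H]1O2
F4 | step 15 | allylic alcohol of F3 (CH2=C(CH2OH) on C1) | C[C@]12CC[C@@H](C(CO)=C)C[C@H](O[Si](C)(C)C(C)(C)C)[C@@]3(C)CC[C@H](O3)[C@](C)(O[Si](CC)(CC)CC)CC[C@H]1O2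
F5 | step 15 | epoxy enal (CH2=C(CHO) on C1) | C[C@]12CC[C@@H](C(C=O)=C)C[C@H](O[Si](C)(C)C(C)(C)C)[C@@]3(C)CC[C@H](O3)[C@](C)(O[Si](CC)(CC)CC)CC[C@H]1O2
F6 | step 15 | epoxy acid (CH2=C(CO2H) on C1) | C[C@]12CC[C@@H](C(C(=O)O)=C)C[C@H](O[Si](C)(C)C(C)(C)C)[C@@]3(C)CC[C@H](O3)[C@](C)(O[Si](CC)(CC)CC)CC[C@H]1O2
F7 | step 15 | (11R,12R)-11-hydroxy seven-membered lactone with 3-OTBS and 8-OTES | C=C1C(=O)O[C@]2(C)CC[C@@H]1C[C@H](O[Si](C)(C)C(C)(C)C)[C@@]1(C)CC[C@H](O1)[C@](C)(O[Si](CC)(CC)CC)CC[C@H]2O
F8 | step 15 | 3,8,11-triol lactone (bis-deacetyl querciformolide C) | C=C1C(=O)O[C@]2(C)CC[C@@H]1C[C@H](O)[C@@]1(C)CC[C@H](O1)[C@](C)(O)CC[C@H]2O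
F9 | step 20 | seven-membered lactol from enal 28 and the C12 hydroxyl | C=C1C(O)O[C@]2(C)CC[C@@H]1C[C@H](OC(C)=O)[C@@]1(C)CC[C@H](O1)[C@](C)(O)CC[C@H]2OC(C)=O
F10 | step 18 | allylic chloride: 26 with CH2=C(CH2Cl) on C1 | C[C@@]1(O)CC[C@@H](C(CCl)=C)C[C@H](OC(C)=O)[C@@]2(C)CC[C@H](O2)[C@](C)(O)CC[C@H]1OC(C)=O
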